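Everything rests on building ring A (the 4-hydroxy-5-methoxynaphthalen-1-yl group on C2 of central ring B) onto ring B instead of coupling it as a finished naphthalene. Ring A carries C4–OH next to the ring-fusion carbon C4a, which in turn neighbours C5–OMe: the imprint of a 2-methoxybenzoyl unit whose only free ortho C–H becomes C8a. A rhodium-catalysed C–H annulation of the 2-methoxybenzoyl sulfoxonium ylide with a ring B aryl silyl alkyne forms A-C1–C8a and A-C2–C3 in one operation, creating the phenolic ring with silicon as a removable marker on A-C2. The alkyne precursor is a 1-benzyloxy-4-bromo-8-methoxynaphthalene bearing the trimethylsilylethynyl group on C2; its bromide later accepts ring C.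

Key step: step 7

Remark: the target SMILES defines no configuration at the two biaryl axes, so they are taken as stereochemically undefined; the route creates no stereocentre.

Step 1
Reactants: 1 naphthalene-1,8-diol
Product: 2 8-methoxynaphthalen-1-ol
Conditions: MeI (1.05 equiv), K2CO3, acetone, reflux
Reagents that add atoms: iodomethane, CI
Why: Williamson ether synthesis; once one hydroxyl is methylated the other is held in a peri hydrogen bond to the new methoxy oxygen and is much less nucleophilic, so one equivalent of MeI should stop at the mono-ether.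

Step 2
Reactants: 2 8-methoxynaphthalen-1-ol
Product: 3 4-bromo-8-methoxynaphthalen-1-ol
Conditions: NBS (1.0 equiv), MeCN, −20 → 0 °C
Reagents that add atoms: N-bromosuccinimide, O=C1CCC(=O)N1Br
Why: Electrophilic aromatic bromination; the free naphthol ring is more electron-rich than the anisole ring and NBS in MeCN without an amine attacks 1-naphthols at the para position C4, one equivalent at low temperature limiting dibromination.

Step 3
Reactants: 3 4-bromo-8-methoxynaphthalen-1-ol
Product: 4 4-bromo-2-iodo-8-methoxynaphthalen-1-ol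
Conditions: NIS (1.05 equiv), TsOH·H2O (10 mol %), MeCN, 0 °C → rt
Reagents that add atoms: N-iodosuccinimide, O=C1CCC(=O)N1I
Why: Electrophilic aromatic iodination; with C4 blocked by bromine the only strongly activated position left on the phenolic ring is C2, ortho to the hydroxyl.

Step 4
Reactants: 4 4-bromo-2-iodo-8-methoxynaphthalen-1-ol
Product: 5 1-(benzyloxy)-4-bromo-2-iodo-8-methoxynaphthalene
Conditions: BnBr, K2CO3, DMF, 60 °C
Reagents that add atoms: benzyl bromide, BrCc1ccccc1
Why: Williamson etherification of the naphthoxide; benzyl is chosen because it survives the acid, base and palladium steps ahead and leaves by hydrogenolysis without touching the methyl ethers.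

Step 5
Reactants: 5 1-(benzyloxy)-4-bromo-2-iodo-8-methoxynaphthalene; 6 ethynyltrimethylsilane
Product: 7 {[1-(benzyloxy)-4-bromo-8-methoxynaphthalen-2-yl]ethynyl}trimethylsilane
Conditions: Pd(PPh3)2Cl2 (3 mol %), CuI (5 mol %), Et3N, THF, rt
Reagents that add atoms: none
Why: Sonogashira coupling; zerovalent palladium inserts into the C–I bond far faster than into C–Br at room temperature, so the alkyne should be installed at C2 only and the bromide kept for ring C.

Step 6
Reactants: 8 2-methoxybenzoyl chloride; 9 trimethylsulfoxonium iodide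
Product: 11 2-[dimethyl(oxo)-λ6-sulfanylidene]-1-(2-methoxyphenyl)ethan-1-one, via dimethylsulfoxonium methylide 10 (not isolated)
Conditions: 9 (3 equiv), KOt-Bu (3 equiv), THF, reflux; then 8, 0 °C → rt
Reagents that add atoms: none
Why: C-Acylation of the Corey–Chaykovsky methylide by the acid chloride, a second equivalent of methylide removing the now acidic proton to give the stabilised keto sulfoxonium ylide.

Step 7
Reactants: 11 2-[dimethyl(oxo)-λ6-sulfanylidene]-1-(2-methoxyphenyl)ethan-1-one; 7 {[1-(benzyloxy)-4-bromo-8-methoxynaphthalen-2-yl]ethynyl}trimethylsilane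
Product: 12 4-[1-(benzyloxy)-4-bromo-8-methoxynaphthalen-2-yl]-8-methoxy-3-(trimethylsilyl)naphthalen-1-ol
Conditions: 11 (1.5 equiv), [Cp*Rh(MeCN)3](SbF6)2 (8 mol %), NaOAc (1 equiv), ClCH2CH2Cl, 80 °C, Ar
Reagents that add atoms: none
Why: The cationic Cp*-rhodium catalyst (trivalent rhodium throughout) binds the ylide carbonyl of 11 and cleaves its only ortho C–H by acetate-assisted metalation, alkyne 7 inserts into the aryl–rhodium bond, the ylide carbon then binds rhodium and expels Me2SO to give a rhodium carbene, the alkenyl group migrates onto the carbene carbon, and protonation of the resulting rhodium enolate releases the naphthol and the catalyst. The closest known reaction type is the rhodium-catalysed annulation of aroyl sulfoxonium ylides with internal alkynes to 1-naphthols. The one new ring, the phenolic ring of ring A, is closed in two events: carbometalation of the alkyne forms A-C1–C8a and the ring-closing 1,1-migratory insertion of the alkenyl ligand into the carbene forms A-C2–C3. No stereocentre is created. The step needs regioselective insertion with ring B on the carbon that bonds to the arene; this is secured by the trimethylsilyl group, whose bulk and whose stabilisation of an adjacent carbon–metal bond should place silicon on the rhodium-bound carbon as in Larock-type annulations of silyl alkynes, while the C5–OMe group occupies the other ortho position so the peri OH/OMe pattern cannot be scrambled. A preformed silver-free cationic complex is used so that no silver salt can desilylate or cyclise the benzyloxy alkyne.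

Step 8
Reactants: 12 4-[1-(benzyloxy)-4-bromo-8-methoxynaphthalen-2-yl]-8-methoxy-3-(trimethylsilyl)naphthalen-1-ol
Product: 13 4-[1-(benzyloxy)-4-bromo-8-methoxynaphthalen-2-yl]-8-methoxynaphthalen-1-ol
Conditions: CF3CO2H, CH2Cl2, 0 °C → rt
Reagents that add atoms: none
Why: Protodesilylation by electrophilic ipso-substitution; protonation at the silicon-bearing carbon is helped by the beta-silicon effect and by relief of strain against the ortho ring B aryl, while the benzyl ether and the bromide should tolerate CF3CO2H in CH2Cl2 at room temperature.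

Step 9
Reactants: 3 4-bromo-8-methoxynaphthalen-1-ol
Product: 14 1-(benzyloxy)-4-bromo-8-methoxynaphthalene
Conditions: BnBr, K2CO3, DMF, 50 °C
Reagents that add atoms: benzyl bromide, BrCc1ccccc1
Why: Williamson etherification of the naphthoxide, giving the ring C unit with the same hydrogenolysable protecting group as ring B.

Step 10
Reactants: 14 1-(benzyloxy)-4-bromo-8-methoxynaphthalene
Product: 15 2-[4-(benzyloxy)-5-methoxynaphthalen-1-yl]-4,4,5,5-tetramethyl-1,3,2-dioxaborolane
Conditions: B2pin2, Pd(dppf)Cl2 (3 mol %), KOAc, 1,4-dioxane, 90 °C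
Reagents that add atoms: bis(pinacolato)diboron, CC1(C)OB(OC1(C)C)B1OC(C)(C)C(C)(C)O1
Why: Miyaura borylation of the aryl bromide; the benzyl and methyl ethers are inert to the weakly basic conditions.

Step 11
Reactants: 13 4-[1-(benzyloxy)-4-bromo-8-methoxynaphthalen-2-yl]-8-methoxynaphthalen-1-ol; 15 2-[4-(benzyloxy)-5-methoxynaphthalen-1-yl]-4,4,5,5-tetramethyl-1,3,2-dioxaborolane
Product: 16 4-{1-(benzyloxy)-4-[4-(benzyloxy)-5-methoxynaphthalen-1-yl]-8-methoxynaphthalen-2-yl}-8-methoxynaphthalen-1-ol
Conditions: 15 (1.5 equiv), Pd(OAc)2 (5 mol %), SPhos (10 mol %), K3PO4, toluene/H2O, 90 °C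
Reagents that add atoms: none
Why: Suzuki–Miyaura coupling at the ring B bromide; the bulky electron-rich SPhos ligand is suited to joining two peri-hindered 1-naphthyl carbons and the free naphthol is tolerated as its phenoxide.

Step 12
Reactants: 16 4-{1-(benzyloxy)-4-[4-(benzyloxy)-5-methoxynaphthalen-1-yl]-8-methoxynaphthalen-2-yl}-8-methoxynaphthalen-1-ol
Product: 17 2,4-bis(4-hydroxy-5-methoxynaphthalen-1-yl)-8-methoxynaphthalen-1-ol
Conditions: H2 (1 atm), 10% Pd/C, EtOAc/MeOH, rt
Reagents that add atoms: none
Why: Catalytic hydrogenolysis of the two benzyl aryl ethers; at atmospheric pressure and room temperature the naphthalene rings and the methyl ethers should not be reduced.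

Compound list
1 | naphthalene-1,8-diol | Oc1cccc2cccc(O)c12 | starting material
2 | 8-methoxynaphthalen-1-ol | COc1cccc2cccc(O)c12 | intermediate
3 | 4-bromo-8-methoxynaphthalen-1-ol | COc1cccc2c(Br)ccc(O)c12 | intermediate
4 | 4-bromo-2-iodo-8-methoxynaphthalen-1-ol | COc1cccc2c(Br)cc(I)c(O)c12 | intermediate
5 | 1-(benzyloxy)-4-bromo-2-iodo-8-methoxynaphthalene | COc1cccc2c(Br)cc(I)c(OCc3ccccc3)c12 | intermediate
6 | ethynyltrimethylsilane | C#C[Si](C)(C)C | starting material
7 | {[1-(benzyloxy)-4-bromo-8-methoxynaphthalen-2-yl]ethynyl}trimethylsilane | COc1cccc2c(Br)cc(C#C[Si](C)(C)C)c(OCc3ccccc3)c12 | intermediate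
8 | 2-methoxybenzoyl chloride | COc1ccccc1C(Cl)=O | starting material
9 | trimethylsulfoxonium iodide | C[S+](C)(C)=O.[I-] | starting material
10 | dimethylsulfoxonium methylide | C=S(C)(C)=O | intermediate
11 | 2-[dimethyl(oxo)-λ6-sulfanylidene]-1-(2-methoxyphenyl)ethan-1-one | COc1ccccc1C(=O)C=S(C)(C)=O | intermediate
12 | 4-[1-(benzyloxy)-4-bromo-8-methoxynaphthalen-2-yl]-8-methoxy-3-(trimethylsilyl)naphthalen-1-ol | COc1cccc2c(-c3cc(Br)c4cccc(OC)c4c3OCc3ccccc3)c([Si](C)(C)C)cc(O)c12 | intermediate
13 | 4-[1-(benzyloxy)-4-bromo-8-methoxynaphthalen-2-yl]-8-methoxynaphthalen-1-ol | COc1cccc2c(-c3cc(Br)c4cccc(OC)c4c3OCc3ccccc3)ccc(O)c12 | intermediate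
14 | 1-(benzyloxy)-4-bromo-8-methoxynaphthalene | COc1cccc2c(Br)ccc(OCc3ccccc3)c12 | intermediate
15 | 2-[4-(benzyloxy)-5-methoxynaphthalen-1-yl]-4,4,5,5-tetramethyl-1,3,2-dioxaborolane | COc1cccc2c(B3OC(C)(C)C(C)(C)O3)ccc(OCc3ccccc3)c12 | intermediate
16 | 4-{1-(benzyloxy)-4-[4-(benzyloxy)-5-methoxynaphthalen-1-yl]-8-methoxynaphthalen-2-yl}-8-methoxynaphthalen-1-ol | COc1cccc2c(-c3cc(-c4ccc(OCc5ccccc5)c5c(OC)cccc45)c4cccc(OC)c4c3OCc3ccccc3)ccc(O)c12 | intermediate
17 | 2,4-bis(4-hydroxy-5-methoxynaphthalen-1-yl)-8-methoxynaphthalen-1-ol | COc1cccc2c(-c3cc(-c4ccc(O)c5c(OC)cccc45)c4cccc(OC)c4c3O)ccc(O)c12 | target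

Total step count: 12. Longest linear sequence: 9 steps (steps 1, 2, 3, 4, 5, 7, 8, 11, 12).

Steps most likely to fail

1. Step 7. The alkyne may insert in the opposite sense, putting ring B on A-C2 and silicon on A-C1. The silyl alkyne may also lose silicon or be attacked by the neighbouring benzyloxy oxygen before it is carbometalated. The fallback sets out from 5 and 15 and comes back to the route at 17; it gives up the annulation and brings in ring A as the same boronate that supplies ring C. Compound 5 would be treated with 15 (2.5 equiv) under Pd(OAc)2/SPhos, K3PO4, toluene/H2O at 100 °C, so that Suzuki–Miyaura coupling takes place first at the iodide and then at the bromide to give 1-(benzyloxy)-2,4-bis[4-(benzyloxy)-5-methoxynaphthalen-1-yl]-8-methoxynaphthalene F1. Hydrogenolysis of its three benzyl ethers (H2, Pd/C, EtOAc/MeOH) should then give 17.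

2. Step 8. The silicon sits meta to the ring A hydroxyl, so ipso-protonation may be slow, and acid strong enough to cleave the C–Si bond may start to cleave or transfer the benzyl group. The fallback sets out from 12 and comes back at 17; it moves the acid step to the end, where no benzyl ether is left. Compound 12 would be coupled with 15 under the conditions of step 11 to give 4-{1-(benzyloxy)-4-[4-(benzyloxy)-5-methoxynaphthalen-1-yl]-8-methoxynaphthalen-2-yl}-8-methoxy-3-(trimethylsilyl)naphthalen-1-ol F2. Hydrogenolysis (H2, Pd/C) would give 2-[4-hydroxy-5-methoxy-2-(trimethylsilyl)naphthalen-1-yl]-4-(4-hydroxy-5-methoxynaphthalen-1-yl)-8-methoxynaphthalen-1-ol F3. Forcing protodesilylation of F3 (neat CF3CO2H, 60 °C, under argon) should then give 17.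

3. Step 11. Protodeboronation of the electron-rich boronate may outrun transmetalation at the hindered, electron-rich aryl palladium centre. The fallback sets out from 14 and 13 and comes back at 16; it replaces boron by zinc. Bromine–lithium exchange on 14 (n-BuLi, THF, −78 °C) would give [4-(benzyloxy)-5-methoxynaphthalen-1-yl]lithium F4, and ZnCl2 would convert it into [4-(benzyloxy)-5-methoxynaphthalen-1-yl]zinc chloride F5. Negishi coupling of F5 (in excess) with 13 under Pd(OAc)2/SPhos in THF at 50 °C should give 16; arylzinc halides are expected to couple faster than they are protonated by the free naphthol.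

Further compounds
F1 | step 7 | 1-(benzyloxy)-2,4-bis[4-(benzyloxy)-5-methoxynaphthalen-1-yl]-8-methoxynaphthalene | COc1cccc2c(-c3ccc(OCc4ccccc4)c4c(OC)cccc34)cc(-c3ccc(OCc4ccccc4)c4c(OC)cccc34)c(OCc3ccccc3)c12
F2 | step 8 | 4-{1-(benzyloxy)-4-[4-(benzyloxy)-5-methoxynaphthalen-1-yl]-8-methoxynaphthalen-2-yl}-8-methoxy-3-(trimethylsilyl)naphthalen-1-ol | COc1cccc2c(-c3cc(-c4ccc(OCc5ccccc5)c5c(OC)cccc45)c4cccc(OC)c4c3OCc3ccccc3)c([Si](C)(C)C)cc(O)c12
F3 | step 8 | 2-[4-hydroxy-5-methoxy-2-(trimethylsilyl)naphthalen-1-yl]-4-(4-hydroxy-5-methoxynaphthalen-1-yl)-8-methoxynaphthalen-1-ol | COc1cccc2c(-c3cc(-c4ccc(O)c5c(OC)cccc45)c4cccc(OC)c4c3O)c([Si](C)(C)C)cc(O)c12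
F4 | step 11 | [4-(benzyloxy)-5-methoxynaphthalen-1-yl]lithium | [Li]c1ccc(OCc2ccccc2)c2c(OC)cccc12
F5 | step 11 | [4-(benzyloxy)-5-methoxynaphthalen-1-yl]zinc chloride | Cl[Zn]c1ccc(OCc2ccccc2)c2c(OC)cccc12
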